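Start from the end.

| flask | starting material | reagent | time |
|---|---|---|---|
| south-west | 0.50 M | 0.300 equiv | 10 min |
| south | 0.50 M | 0.500 equiv | 10 min |
| north-east | 0.50 M | 0.800 equiv | 10 min |
| east | 0.50 M | 1.20 equiv | 10 min |
| south-east | 0.50 M | 1.50 equiv | 10 min |

    starting material + reagent → other mono adduct + by-product (k1 = 0.149 M⁻¹ s⁻¹)
    reagent + single product → double product + by-product (k2 = 0.169 M⁻¹ s⁻¹)
    starting material + reagent → single product + by-product (k3 = 0.0822 M⁻¹ s⁻¹)
    single product ⇌ isomer of the product (K4 = 1.4, k4 = 0.178 s⁻¹)
    reagent + other mono adduct → double product + by-product (k5 = 0.0392 M⁻¹ s⁻¹)

- amount of single product at the end, in percent of the starting material charged for south-west, south, north-east, east, south-east, in this order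
- how that number moves from the first to the last of them (rises, then falls / rises all the way / falls all the way / hardly changes / falls, then rises)

- "hardly changes" means that all values lie within two and a half points (for a concentration: within two and a half percent of the largest)
- run time (south-west): 10 min

In south-west, step 1 alone, with reagent held at its charge as if it never ran down, gives starting material a notional half-life of 0.52 min, far shorter than the 10 min of the run, so I take the end state to be reagent spent, with reagent as the limiting reagent. The relaxation half-life of single product and isomer is 2.27 s, short against the 10 min, so at the end I take the two as one pool in equilibrium, with a share of single product of 41.7%. While reagent lasts this is rougher: with starting material held at its charge, reagent in south-west has a half-life of 6.00 s, which is 2.64 times that relaxation half-life. Of the starting material consumed, 35.6% enters this pool.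

Dividing each rate by the rate at which starting material falls removes both reagent and time. What remains is a selectivity factor, the drain ratio α: the pool's rate constant for taking reagent, weighted by its share, over the summed constants for starting material, 0.305. The other mono adduct has its own ratio, β = 0.170. With a the fraction of starting material left, and the share of single product held at its end value throughout, I get two approximate curves:

c(single product) / c(starting material charged) = 0.213 × (a^α − a)

c(other mono adduct) / c(starting material charged) = 0.776 × (a^β − a)

The bracket for south-west does not use these curves for the pool. For the upper bound, suppose every reagent molecule takes starting material and the pool loses nothing to the second addition: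

a = 70.0%, single product 4.44%

For the lower bound, suppose the whole pool stands as single product until the reagent is gone, which raises the drain ratio to 0.731. At the a above, this harshest case leaves 1.96% as double product, and at any higher a it leaves less, so a stays below the value on the next line, where the pool is then shared out at its end value:

a = 72.0%, single product 3.67%

The curve peaks where a equals α raised to the power one over one minus α:

a = 18.1%, single product 8.79%

Adding up the reagent spent at that point puts the turn at a charge of 0.987 equiv.

The forecast gives 4.05%, 6.2%, 8.3%, 8.1% and 5.2%, which rises, then falls, so that the number “peaks near 1 equiv”. Its south-west value lies inside my bracket.

The flask gives 3.96%, 6.01%, 7.97%, 7.75% and 4.95%: rises, then falls. South-west stands 0.48 percentage points below my upper bound and 0.29 points above my lower one. The row turns at 0.98 equiv, beside my 0.987 equiv. North-east keeps 31% of its starting material and east 8.5%, one on each side of the peak at 18.1%. South-east keeps 1.2%, and with α = 0.305 the curve gives 5.27% there, against a reading of 4.95%.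

The numbers of this flask come from no measurement; the result is computed.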